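The cyclohexane is opened retrosynthetically at C1–C2 (C1 = quaternary oxirane carbon, C2 = neighbouring acetoxy carbon). This leads to an acyclic keto aldehyde whose stereocentres C6, C5, C4 and C3 are C2–C5 of D-gulonic acid. A SmI2 pinacol coupling of the C1 ketone with the C2 aldehyde makes that bond, closes the six-membered ring and sets C1 and C2 in one operation. It exploits the cis C1–O/C2–O pair, which is trans to both flanking oxygens, C6–O and C3–O. The precursor bears only ethers: PMB on C3–O and C7–O, benzyl on C4–O, an acetonide on C5–O/C6–O. Later C1–O displaces C6–O (cyclic sulfate) to give the oxirane.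

Key step: step 11

**Conventions and design remarks**
- Target numbering is used for every intermediate. C1 is the quaternary carbon (it bears C7H2O), C2 and C3 are the acetoxy carbons, C4 and C5 the carbinol carbons, and C6 the oxirane CH.
- With C1→C6 drawn clockwise, α is below and β is above the ring. In the target, C1–O, C2–O, C4–O and C6–O are α; C3–O, C5–O and C7 are β.
- Gulonic acid C1–C6 become C1, C6, C5, C4, C3, C2. C7 comes from the ylide.
- PMB = 4-methoxybenzyl, Bn = benzyl, Bz = benzoyl.
- In cyclitol 14 two oxygen pairs are cis: the new C1–O/C2–O pair (α) and the C5–O/C6–O pair (β). The second pair is what allows the acetonide and later the cyclic sulfate. C6–O is β up to 20 and is inverted in step 17.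
- C4–O is benzylated while C1 is an alkene carbon. On an amide or ester, the C4 alkoxide sits cis to C1 on the dioxolane and would re-close the γ-lactone.
- The C1 ketone is released only in step 10. With C3–OH free it would be locked as a six-membered hemiketal, it would not survive step 9, and C6 would be exposed to base.
- Read from its aldehyde, keto aldehyde 13 is an L-gluco-heptos-6-ulose. The same chain read from the ketone end is D-gulo.
- Assumption: centres that are erased later (anomeric C in 3, C1 in 7–12, acetal CH in 11, S in 19) are carried as mixtures.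

## Route

**Step 1**
Reactants: 1 D-gulono-1,4-lactone
Product: 2 2,3:5,6-di-O-isopropylidene-D-gulono-1,4-lactone
Conditions: Me2C(OMe)2, acetone, TsOH·H2O (cat.), rt
Reagents that add atoms: 2,2-dimethoxypropane, COC(C)(C)OC
Why: Acid-catalysed acetonide formation (transacetalisation) takes up the two 1,2-diols on offer, the cis ring diol (future C6–O/C5–O) and the side-chain diol (future C3–O/C2–O), and touches no stereocentre.

**Step 2**
Reactants: 2 2,3:5,6-di-O-isopropylidene-D-gulono-1,4-lactone
Product: 3 2,3:5,6-di-O-isopropylidene-D-gulofuranose (anomers)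
Conditions: i-Bu2AlH (1.1 equiv), CH2Cl2, −78 °C; aq. potassium sodium tartrate
Reagents that add atoms: none
Why: Partial lactone reduction: the aluminium hemiacetal formed by hydride addition is stable at −78 °C and gives the lactol only on work-up, so over-reduction should not occur.

**Step 3**
Reactants: 3 2,3:5,6-di-O-isopropylidene-D-gulofuranose; 4 methyltriphenylphosphonium bromide
Product: 5 1,2-dideoxy-3,4:6,7-di-O-isopropylidene-D-gulo-hept-1-enitol (C1=C7 alkene, C4–OH free)
Conditions: 4 (3 equiv), KOt-Bu, THF, 0 °C → rt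
Reagents that add atoms: methyltriphenylphosphonium bromide (4), C[P+](c1ccccc1)(c1ccccc1)c1ccccc1.[Br-]
Why: Wittig methylenation of the aldehyde tautomer of the lactol adds C7, turns C1 into an inert alkene carbon and releases C4–OH as the only hydroxyl, the non-stabilised ylide reacting faster than C6 can epimerise.

**Step 4**
Reactants: 5 heptenitol with free C4–OH
Product: 6 C4-O-benzyl heptenitol (5-O-benzyl-1,2-dideoxy-3,4:6,7-di-O-isopropylidene-D-gulo-hept-1-enitol)
Conditions: NaH, BnBr, Bu4NI (cat.), DMF, 0 °C → rt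
Reagents that add atoms: benzyl bromide, BrCc1ccccc1
Why: Williamson etherification of the only hydroxyl; since C1 is not a carbonyl carbon, the C4 alkoxide has nothing to attack and cannot re-form a lactone.

**Step 5**
Reactants: 6 C4-O-benzyl heptenitol
Product: 7 C1,C7-diol (C1 epimers; C4–OBn, C5,C6- and C2,C3-acetonides)
Conditions: OsO4 (cat.), NMO, acetone/H2O, rt
Reagents that add atoms: OsO4, O=[Os](=O)(=O)=O (catalytic oxygen carrier); N-methylmorpholine N-oxide, C[N+]1([O-])CCOCC1; water, O
Why: Upjohn dihydroxylation of the only alkene introduces C1–O and C7–O; the configuration at C1 is irrelevant because step 10 erases it.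

**Step 6**
Reactants: 7 C1,C7-diol
Product: 9 C7-O-PMB ether (C1–OH free), via stannylene acetal 8 (not isolated)
Conditions: Bu2SnO, toluene, reflux (−H2O); then PMBCl, Bu4NI (cat.), toluene, 90 °C
Reagents that add atoms: 4-methoxybenzyl chloride, COc1ccc(CCl)cc1; dibutyltin oxide, CCCC[Sn](=O)CCCC (tin is kept only in 8)
Why: Stannylene-acetal-mediated monoalkylation directs the electrophile to the primary oxygen of a terminal 1,2-diol, so C7–O is etherified and C1–OH stays free for oxidation.

**Step 7**
Reactants: 9 C7-O-PMB ether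
Product: 10 C1,C2,C3-triol (C5,C6-acetonide kept)
Conditions: AcOH/H2O (4:1), rt
Reagents that add atoms: none
Why: Selective acetal hydrolysis: the monosubstituted terminal dioxolane is cleaved much faster than the cis-disubstituted internal one, and Bn and PMB ethers are inert to aqueous acetic acid.

**Step 8**
Reactants: 10 C1,C2,C3-triol
Product: 11 C2,C3-O-(4-methoxybenzylidene) acetal (C1–OH free)
Conditions: 4-MeOC6H4CH(OMe)2, PPTS (cat.), CH2Cl2, rt
Reagents that add atoms: 4-methoxybenzaldehyde dimethyl acetal, COc1ccc(cc1)C(OC)OC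
Why: Acid-catalysed transacetalisation; only C2–OH and C3–OH can share a five-membered acetal, C1–OH is too remote, and PPTS is too weak to move the internal acetonide.

**Step 9**
Reactants: 11 C2,C3-O-(4-methoxybenzylidene) acetal
Product: 12 C1,C2-diol with C3–OPMB, C4–OBn, C7–OPMB and C5,C6-acetonide
Conditions: i-Bu2AlH (5 equiv), CH2Cl2, −78 → 0 °C; aq. potassium sodium tartrate
Reagents that add atoms: none
Why: Regioselective reductive opening of a 4-methoxybenzylidene acetal: aluminium binds the less hindered primary oxygen, that C–O bond breaks and hydride quenches the oxocarbenium ion, which leaves PMB on the secondary C3–O and frees C2–OH.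

**Step 10**
Reactants: 12 C1,C2-diol
Product: 13 keto aldehyde, 3-O-benzyl-4,5-O-isopropylidene-2,7-bis-O-(4-methoxybenzyl)-L-gluco-heptos-6-ulose (C2 aldehyde, C1 ketone)
Conditions: Dess–Martin periodinane (3 equiv), CH2Cl2, 0 °C → rt; used directly after drying
Reagents that add atoms: none
Why: Dess–Martin oxidation converts the secondary C1–OH and the primary C2–OH in one non-basic operation, so C3 and C6 should not epimerise and no β-alkoxide should be eliminated.

**Step 11**
Reactants: 13 keto aldehyde
Product: 14 branched cyclitol with free cis C1,C2-diol (C1–OH α, C7 β, C2–OH α, C3–OPMB β, C4–OBn α, C5,C6-acetonide β)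
Conditions: SmI2 (3 equiv, 0.1 M in THF), t-BuOH (3 equiv), THF, −78 °C → rt, slow addition of 13, no HMPA; aq. NaHCO3
Reagents that add atoms: none
Why: Divalent samarium transfers one electron to the more easily reduced C2 aldehyde, the samarium-bound ketyl adds to the samarium-activated C1 ketone, and a second electron plus protonation give the diol; this is the intramolecular pinacol coupling known for sugar-derived dialdehydes and keto aldehydes on the way to inositols and branched cyclitols. The cyclohexane closes in a 6-exo-trig mode through a chair in which C3–OPMB, C4–OBn, C5–O and the CH2OPMB arm are equatorial. Bridging of both carbonyl oxygens by trivalent samarium keeps C1–O and C2–O on one face, so the diol is cis. C2 is set by C3–OPMB and C1 by the acetonide oxygen on C6, because each developing C–O bond turns away from the neighbouring C–O dipole; both neighbours are β, so the two preferences reinforce each other and should place both hydroxyls α. The step needs closure to outrun plain carbonyl reduction and loss of an α-oxygen: the cis-dioxolane pre-folds the chain, every α-substituent is a poor ether leaving group, and strongly reducing additives are left out.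

**Step 12**
Reactants: 14 branched cyclitol
Product: 15 C1,C2,C3,C7-tetraol (C4–OBn, C5,C6-acetonide)
Conditions: DDQ (3 equiv), CH2Cl2/pH 7 phosphate buffer, 0 °C → rt
Reagents that add atoms: none
Why: Oxidative PMB cleavage: DDQ abstracts hydride from the two electron-rich benzylic positions and water hydrolyses the oxocarbenium ions, while the plain benzyl ether and the acetonide persist and the water-rich medium disfavours capture by neighbouring hydroxyls.

**Step 13**
Reactants: 15 tetraol
Product: 17 2,3-di-O-acetyl-7-O-benzoyl cyclitol acetonide (C1–OH free), via 7-O-benzoate 16 (not isolated)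
Conditions: BzCl (1.05 equiv), pyridine, CH2Cl2, −40 → −20 °C; then Ac2O (excess), 0 °C → rt, no DMAP
Reagents that add atoms: benzoyl chloride, O=C(Cl)c1ccccc1; acetic anhydride, CC(=O)OC(C)=O
Why: Chemoselective sequential acylation: at low temperature one equivalent of BzCl should take the only primary hydroxyl, and Ac2O/pyridine then esterifies the two equatorial secondary hydroxyls and leaves the axial tertiary C1–OH untouched.

**Step 14**
Reactants: 17 triester acetonide
Product: 18 C1,C5,C6-triol triester
Conditions: TFA/H2O (9:1), CH2Cl2, 0 °C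
Reagents that add atoms: none
Why: Acid hydrolysis of the isopropylidene acetal; the esters, the benzyl ether and the electronically deactivated tertiary carbinol tolerate cold aqueous TFA.

**Step 15**
Reactants: 18 triol triester
Product: 19 C5,C6 cyclic sulfite (epimers at sulfur)
Conditions: SOCl2, Et3N, CH2Cl2, 0 °C
Reagents that add atoms: thionyl chloride, O=S(Cl)Cl
Why: Cyclic sulfite formation needs two hydroxyls that can span a five-membered ring; only the cis C5–OH (equatorial)/C6–OH (axial) pair qualifies, since C1–OH is tertiary and trans-diaxial to C6–OH.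

**Step 16**
Reactants: 19 cyclic sulfite
Product: 20 C5,C6 cyclic sulfate
Conditions: RuCl3·xH2O (cat.), NaIO4, MeCN/CH2Cl2/H2O, 0 °C, short contact time
Reagents that add atoms: sodium periodate, [Na+].[O-]I(=O)(=O)=O
Why: RuO4-catalysed oxidation of a sulfite to the sulfate is far faster at 0 °C than attack on a benzyl ether or a benzoate ring.

**Step 17**
Reactants: 20 cyclic sulfate
Product: 22 C4-O-benzyl epoxy alcohol (C1,C6-oxirane α; C5–OH free), via sodium epoxy sulfate 21 (not isolated)
Conditions: NaH (1.05 equiv), THF (dilute), 0 °C; then H2SO4 (cat.), H2O (2 equiv), THF, rt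
Reagents that add atoms: sodium hydride, [Na+].[H-] (sodium is kept only in 21)
Why: Intramolecular SN2 opening of a cyclic sulfate by a neighbouring alkoxide (3-exo-tet, the hydroxy cyclic sulfate to epoxide conversion): C1–O and the C6–O bond are trans-diaxial in the favoured chair, so backside attack inverts C6 and puts the oxirane on the α face, attack at C5 would need an oxetane, any acyl shift to C1–O is reversible whereas closure is not, and the remaining C5 sulfate monoester is hydrolysed with S–O cleavage and retention.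

**Step 18**
Reactants: 22 C4-O-benzyl epoxy alcohol
Product: 23 target CNP0171674.1
Conditions: H2 (1 atm), Pd(OH)2/C, EtOAc, rt
Reagents that add atoms: none
Why: Catalytic hydrogenolysis of the benzyl ether under neutral conditions in a non-nucleophilic solvent; the non-benzylic, electron-poor oxirane and the esters should survive, and no base is present to move the C3 acetate to C4–OH.

## Compound list

1 | D-gulono-1,4-lactone | OC[C@@H](O)[C@@H]1OC(=O)[C@H](O)[C@@H]1O | starting material
2 | 2,3:5,6-di-O-isopropylidene-D-gulono-1,4-lactone | CC1(C)OC[C@@H](O1)[C@@H]2OC(=O)[C@@H]3OC(C)(C)O[C@H]23 | intermediate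
3 | 2,3:5,6-di-O-isopropylidene-D-gulofuranose (anomers) | CC1(C)OC[C@@H](O1)[C@@H]2OC(O)[C@@H]3OC(C)(C)O[C@H]23 | intermediate
4 | methyltriphenylphosphonium bromide | C[P+](c1ccccc1)(c1ccccc1)c1ccccc1.[Br-] | starting material
5 | 1,2-dideoxy-3,4:6,7-di-O-isopropylidene-D-gulo-hept-1-enitol (C4–OH free) | CC1(C)OC[C@@H](O1)[C@H](O)[C@H]2OC(C)(C)O[C@H]2C=C | intermediate
6 | 5-O-benzyl-1,2-dideoxy-3,4:6,7-di-O-isopropylidene-D-gulo-hept-1-enitol (C4–OBn) | CC1(C)OC[C@@H](O1)[C@H](OCc2ccccc2)[C@H]3OC(C)(C)O[C@H]3C=C | intermediate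
7 | C1,C7-diol, C1 epimers | CC1(C)OC[C@@H](O1)[C@H](OCc2ccccc2)[C@H]3OC(C)(C)O[C@H]3C(O)CO | intermediate
8 | C1,C7-O-dibutylstannylene acetal of 7 | CC1(C)OC[C@@H](O1)[C@H](OCc2ccccc2)[C@H]3OC(C)(C)O[C@H]3C4CO[Sn](CCCC)(CCCC)O4 | intermediate
9 | C7-O-PMB ether, C1–OH free | CC1(C)OC[C@@H](O1)[C@H](OCc2ccccc2)[C@H]3OC(C)(C)O[C@H]3C(O)COCc4ccc(OC)cc4 | intermediate
10 | C1,C2,C3-triol | OC[C@@H](O)[C@H](OCc2ccccc2)[C@H]3OC(C)(C)O[C@H]3C(O)COCc4ccc(OC)cc4 | intermediate
11 | C2,C3-O-(4-methoxybenzylidene) acetal | COc1ccc(cc1)C5OC[C@@H](O5)[C@H](OCc2ccccc2)[C@H]3OC(C)(C)O[C@H]3C(O)COCc4ccc(OC)cc4 | intermediate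
12 | C1,C2-diol with C3–OPMB | OC[C@@H](OCc1ccc(OC)cc1)[C@H](OCc2ccccc2)[C@H]3OC(C)(C)O[C@H]3C(O)COCc4ccc(OC)cc4 | intermediate
13 | keto aldehyde, 3-O-benzyl-4,5-O-isopropylidene-2,7-bis-O-(4-methoxybenzyl)-L-gluco-heptos-6-ulose | O=C[C@@H](OCc1ccc(OC)cc1)[C@H](OCc2ccccc2)[C@H]3OC(C)(C)O[C@H]3C(=O)COCc4ccc(OC)cc4 | intermediate
14 | branched cyclitol with free cis C1,C2-diol | COc1ccc(CO[C@H]2[C@H](OCc3ccccc3)[C@H]4OC(C)(C)O[C@H]4[C@@](O)(COCc5ccc(OC)cc5)[C@@H]2O)cc1 | intermediate
15 | C1,C2,C3,C7-tetraol | O[C@H]1[C@H](OCc2ccccc2)[C@H]3OC(C)(C)O[C@H]3[C@@](O)(CO)[C@@H]1O | intermediate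
16 | 7-O-benzoate triol | O[C@H]1[C@H](OCc2ccccc2)[C@H]3OC(C)(C)O[C@H]3[C@@](O)(COC(=O)c4ccccc4)[C@@H]1O | intermediate
17 | 2,3-di-O-acetyl-7-O-benzoyl cyclitol acetonide | CC(=O)O[C@H]1[C@H](OCc2ccccc2)[C@H]3OC(C)(C)O[C@H]3[C@@](O)(COC(=O)c4ccccc4)[C@@H]1OC(C)=O | intermediate
18 | C1,C5,C6-triol triester | CC(=O)O[C@H]1[C@H](OCc2ccccc2)[C@@H](O)[C@@H](O)[C@@](O)(COC(=O)c3ccccc3)[C@@H]1OC(C)=O | intermediate
19 | C5,C6 cyclic sulfite | CC(=O)O[C@H]1[C@H](OCc2ccccc2)[C@H]3OS(=O)O[C@H]3[C@@](O)(COC(=O)c4ccccc4)[C@@H]1OC(C)=O | intermediate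
20 | C5,C6 cyclic sulfate | CC(=O)O[C@H]1[C@H](OCc2ccccc2)[C@H]3OS(=O)(=O)O[C@H]3[C@@](O)(COC(=O)c4ccccc4)[C@@H]1OC(C)=O | intermediate
21 | sodium C5-sulfate of the C1,C6-epoxide | CC(=O)O[C@H]1[C@H](OCc2ccccc2)[C@@H](OS(=O)(=O)[O-])[C@@H]3O[C@]3(COC(=O)c4ccccc4)[C@@H]1OC(C)=O.[Na+] | intermediate
22 | C4-O-benzyl epoxy alcohol | CC(=O)O[C@H]1[C@H](OCc2ccccc2)[C@@H](O)[C@@H]3O[C@]3(COC(=O)c4ccccc4)[C@@H]1OC(C)=O | intermediate
23 | CNP0171674.1 (C1,C6-α-epoxide, C2-α and C3-β acetates, C4-α and C5-β hydroxyls, C7 benzoate) | CC(=O)O[C@H]1[C@H](O)[C@@H](O)[C@@H]2O[C@]2(COC(=O)c2ccccc2)[C@@H]1OC(C)=O | target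

Total step count: 18. Longest linear sequence: 18 steps (1 → 23).

## Steps most likely to fail

**1. Step 11 (pinacol closure).**
- Risk: plain reduction of the carbonyl groups without C–C bond formation, reductive loss of an α-alkoxy group, or weak facial control.
- Fallback, from 13 back to 14: the C1–C2 bond is made by olefin metathesis instead of reductive coupling. Double Wittig methylenation of 13 (Ph3P=CH2 from 4 and KN(SiMe3)2, THF, −78 → 0 °C) should give the 1,7-diene F1. Second-generation Grubbs catalyst in refluxing CH2Cl2 should close it to the trisubstituted C1=C2 cyclohexene F2. OsO4/NMO then adds both hydroxyls syn from the α face, anti to the allylic C3–OPMB and C6–O groups and to the β-fused dioxolane, which gives 14.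

**2. Step 17 (oxirane closure and sulfate hydrolysis).**
- Risk: acyl shift or ester cleavage at the alkoxide stage outrunning closure, or acid opening of the oxirane while the sulfate monoester is hydrolysed.
- Fallback, from 18 back to 22: single activation of C6–OH replaces the cyclic sulfate, so neither strong base nor mineral acid is needed. TESCl (1.05 equiv), imidazole, CH2Cl2, −40 °C should silylate the accessible equatorial C5–OH and give the 5-O-triethylsilyl ether F3. Tf2O, pyridine, CH2Cl2, −20 °C should convert the axial C6–OH into the 6-O-triflate F4. On warming in pyridine, the neutral trans-diaxial C1–OH should displace the triflate to give the silylated epoxide F5. AcOH/THF/H2O at rt then removes the silyl group and gives 22.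

**3. Step 13 (benzoylation of one hydroxyl out of four).**
- Risk: competing benzoylation of the equatorial C2–OH or C3–OH, because the primary C7–OH is neopentyl-like.
- Fallback, from 15 back to 17: a bulky temporary group separates the two acylations. TBSCl, imidazole, DMF, 0 °C should give the 7-O-TBS ether F6. Ac2O/pyridine gives its 2,3-diacetate F7. HF·pyridine in THF/pyridine at 0 °C frees C7–OH to give the diacetate alcohol F8. BzCl/pyridine then benzoylates the only reactive hydroxyl and gives 17.

## Further compounds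

F1 | step 11 | 1,7-diene (C1 and C2 carbonyls of 13 methylenated) | C=C[C@@H](OCc1ccc(OC)cc1)[C@H](OCc2ccccc2)[C@H]3OC(C)(C)O[C@H]3C(=C)COCc4ccc(OC)cc4
F2 | step 11 | C1=C2 cyclohexene | COc1ccc(CO[C@H]2[C@H](OCc3ccccc3)[C@H]4OC(C)(C)O[C@H]4C(COCc5ccc(OC)cc5)=C2)cc1
F3 | step 17 | 5-O-triethylsilyl ether of 18 | CC(=O)O[C@H]1[C@H](OCc2ccccc2)[C@@H](O[Si](CC)(CC)CC)[C@@H](O)[C@@](O)(COC(=O)c3ccccc3)[C@@H]1OC(C)=O
F4 | step 17 | 6-O-triflate of F3 | CC(=O)O[C@H]1[C@H](OCc2ccccc2)[C@@H](O[Si](CC)(CC)CC)[C@@H](OS(=O)(=O)C(F)(F)F)[C@@](O)(COC(=O)c3ccccc3)[C@@H]1OC(C)=O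
F5 | step 17 | 5-O-triethylsilyl ether of 22 | CC(=O)O[C@H]1[C@H](OCc2ccccc2)[C@@H](O[Si](CC)(CC)CC)[C@@H]3O[C@]3(COC(=O)c4ccccc4)[C@@H]1OC(C)=O
F6 | step 13 | 7-O-tert-butyldimethylsilyl ether of 15 | O[C@H]1[C@H](OCc2ccccc2)[C@H]3OC(C)(C)O[C@H]3[C@@](O)(CO[Si](C)(C)C(C)(C)C)[C@@H]1O
F7 | step 13 | 2,3-di-O-acetate of F6 | CC(=O)O[C@H]1[C@H](OCc2ccccc2)[C@H]3OC(C)(C)O[C@H]3[C@@](O)(CO[Si](C)(C)C(C)(C)C)[C@@H]1OC(C)=O
F8 | step 13 | 2,3-di-O-acetate with free C7–OH | CC(=O)O[C@H]1[C@H](OCc2ccccc2)[C@H]3OC(C)(C)O[C@H]3[C@@](O)(CO)[C@@H]1OC(C)=O
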